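Locants are those of the target's hexahydroinden-1-one core (C1 ketone, C2 CO2Me, C3 and C5 hexadecyl, C4 CO2Me, C7 CO2H, ring fusion C3a/C7a) and are kept for all intermediates.
Retrosynthetic cuts, in order: C3–hexadecyl (organocopper addition–elimination on an enol lactone tied to the C4 carboxyl); C2–C3 and C1–C2 (Dieckmann closure onto a C3 lactone, malonate acylation of a C1 acid); the C1 acid/C3 lactone pair back to the C1–C3 bond of a cyclobutanone (Baeyer–Villiger); C1–C7a (photochemical 1,3-acyl shift from C6); C3a–C4, C5–C6 and the C3–O ketal bond (intramolecular Diels–Alder, phenol oxidation).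
Forward ring order: cyclohexene inside a bicyclo[2.2.2]octenone with a fused tetrahydrofuran (step 4), cis-fused cyclobutanone C1–C3–C3a–C7a (step 5), γ-lactone plus C1 acid (step 9), cyclopentane-1,3-dione (step 11), cyclopentenone carrying the second chain (step 14).
Enabling feature: C1 is bonded to C7a, C7a is allylic to C6=C7 while the C7 ester is conjugated, and C1 and C3 are both oxygenated. The C1–C7a bond is therefore the 1,3-shift image of a C1–C6 bond in a bicyclo[2.2.2]oct-5-en-2-one laid over the ring C3a–C4–C5–C6–C7–C7a, whose C1(=O)–C3(ketal) bridge is the OH/OMe edge of an isovanillate.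
Stereochemistry: the O–CH2 tether and the (E)-alkene fix C3a and C4 in the cycloaddition, the suprafacial acyl shift fixes C7a, kinetic protonation of an ester dienolate on the convex face fixes C7, and the absolute configuration comes from resolution of the cycloadduct.

Key step: step 5

Assumption: the oxidative ketalisation in step 4 is not enantioselective, so 7 and 8 form as racemates; 8 is resolved by preparative HPLC on a chiral stationary phase, and every SMILES string shows the enantiomer that leads to the target.

Step 1
Reactants: 1 isovanillic acid (3-hydroxy-4-methoxybenzoic acid)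
Product: 2 tert-butyl 3-hydroxy-4-methoxybenzoate
Conditions: Me2NCH(OtBu)2, toluene, 80 °C
Reagents that add atoms: N,N-dimethylformamide di-tert-butyl acetal, CN(C)C(OC(C)(C)C)OC(C)(C)C
Why: Esterification with the formamide acetal transfers tert-butyl to the carboxylate through an ion pair under neutral conditions and should leave the less acidic phenol free.

Step 2
Reactants: 3 heptadecanal; 4 triethyl phosphonoacetate
Product: 5 ethyl (E)-nonadec-2-enoate
Conditions: NaH, THF, 0 °C → rt
Reagents that add atoms: none
Why: Horner–Wadsworth–Emmons olefination of an unbranched aldehyde with a stabilised phosphonate anion gives the (E)-enoate.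

Step 3
Reactants: 5 ethyl (E)-nonadec-2-enoate
Product: 6 (E)-nonadec-2-en-1-ol
Conditions: DIBAL-H (2.2 equiv), CH2Cl2, −78 → 0 °C; Rochelle salt
Reagents that add atoms: none
Why: DIBAL-H reduces the enoate in the 1,2-sense to the allylic alcohol without touching the (E)-alkene.

Step 4
Reactants: 2 tert-butyl 3-hydroxy-4-methoxybenzoate; 6 (E)-nonadec-2-en-1-ol
Product: 8 cycloadduct: bicyclo[2.2.2]oct-5-en-2-one with the C1 ketone between C6 and ketal C3 (OMe; O–CH2–C4 tetrahydrofuran); C7=C7a with CO2tBu on C7; C5 hexadecyl trans to the C4 arm, via mixed o-quinone monoketal 7 (not isolated)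
Conditions: PhI(OAc)2, 6 (3 equiv, excess recovered), CH2Cl2, 0 °C → rt; toluene, 110 °C; preparative HPLC on a chiral stationary phase
Reagents that add atoms: none
Why: Oxidation of the guaiacol-type phenol with PhI(OAc)2 in the presence of the alkenol gives the mixed o-quinone monoketal (masked o-benzoquinone), whose tethered alkene adds across C3a and C6 in an intramolecular Diels–Alder reaction; the two-atom O–CH2 tether forces bonding on the face of that ketal oxygen and the (E)-geometry places the hexadecyl group trans to the CH2O arm, so a single racemic diastereomer is expected and is resolved on the chiral phase.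

Step 5
Reactants: 8 cycloadduct
Product: 9 cis-fused cyclobutanone (C1, C3, C3a, C7a) on the cyclohexene; C6=C7 enoate; ketal and tetrahydrofuran retained; C1 on C7a cis to C3 on C3a and syn to the C4 arm
Conditions: hν (Hg lamp, Pyrex, λ ≥ 300 nm), degassed benzene, rt, to partial conversion; recovered 8 recycled
Reagents that add atoms: none
Why: Direct n→π* excitation of the β,γ-unsaturated ketone cleaves the C1–C6 bond (Norrish type I) to a singlet acyl/allyl radical pair, and the acyl carbon recombines at the far allyl terminus C7a while the alkene moves to C6=C7; this is the photochemical 1,3-acyl shift known for bicyclo[2.2.2]oct-5-en-2-ones made from masked o-benzoquinones. The four-membered ring C1–C3–C3a–C7a closes by this intramolecular radical recombination, formally a suprafacial [1,3]-sigmatropic shift and not a polar cyclisation. The one new stereocentre, C7a, is controlled by the bridge itself: C1 stays bonded to C3, which sits on C3a, so it can reach C7a only on the face the ketone bridge already occupied, giving the cis-fused cyclobutanone syn to the C4 arm. The step needs the singlet 1,3-shift to beat the triplet oxa-di-π-methane rearrangement, α-cleavage towards C3 with decarbonylation, and secondary photolysis of 9, which is itself a β,γ-unsaturated ketone. Direct irradiation without sensitiser in benzene, a Pyrex cut-off that leaves the enoate π→π* band unexcited, allyl stabilisation of the C6–C7–C7a radical and interruption at partial conversion should secure this.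

Step 6
Reactants: 9 cyclobutanone
Product: 10 cyclobutanol (C1–OH on the concave face)
Conditions: NaBH4, MeOH/CH2Cl2, −20 °C
Reagents that add atoms: none
Why: Borohydride reduction of the strained cyclobutanone is fast and leaves enoate and ketal alone, with hydride expected from the convex face to give the endo carbinol; this stereocentre is of no consequence because the ketone returns in step 8, and the reduction removes the acidic α-proton at C7a before base is used.

Step 7
Reactants: 10 cyclobutanol
Product: 11 β,γ-unsaturated ester: C5=C6, C7–H, CO2tBu on C7 cis to C1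
Conditions: LDA (2.5 equiv), HMPA, THF, −78 °C; inverse quench into AcOH/THF, −78 °C
Reagents that add atoms: none
Why: Deconjugative protonation: LDA/HMPA forms the alkoxide and then removes the γ-proton at C5 of the enoate, and kinetic α-protonation of the ester dienolate at C7 by excess acetic acid from the open convex face, anti to the pseudoaxial cyclobutane carbon C1 on C7a, should place CO2tBu cis to C1.

Step 8
Reactants: 11 deconjugated cyclobutanol
Product: 12 cyclobutanone with C5=C6 and the C7 stereocentre
Conditions: Dess–Martin periodinane, NaHCO3, CH2Cl2, 0 °C → rt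
Reagents that add atoms: none
Why: Dess–Martin oxidation restores the cyclobutanone under buffered, non-basic conditions that should not epimerise C7 or move the alkene back into conjugation.

Step 9
Reactants: 12 cyclobutanone
Product: 14 lactone acid: C7a–CO2H (C1) and cis-fused γ-lactone C3(=O)–O–CH2–C4, via acyloxy orthoester lactone 13 (not isolated)
Conditions: 30% H2O2, AcOH/H2O (9:1), 0 °C → rt; toluene azeotrope
Reagents that add atoms: hydrogen peroxide, OO; water, O
Why: Baeyer–Villiger oxidation of a cyclobutanone with aqueous hydrogen peroxide in acetic acid is strain-driven and is known to spare ring alkenes; the dialkoxy-substituted C3 should migrate with retention in preference to the secondary C7a, so oxygen enters between C1 and C3, and the aqueous acid hydrolyses the acyloxy orthoester to the C1 acid, the C3 γ-lactone and methanol.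

Step 10
Reactants: 14 lactone acid
Product: 17 β-keto ester C7a–C1(=O)–CH2–CO2Me (the CH2 is C2; lactone retained), via acyl imidazole 15 (not isolated), via acylmalonic half ester 16 (not isolated)
Conditions: CDI, THF, rt; then KO2CCH2CO2Me, MgCl2, Et3N, MeCN, rt → 40 °C; 1 M HCl
Reagents that add atoms: potassium methyl malonate, COC(=O)CC(=O)[O-].[K+]
Why: Masamune–Brooks homologation: the acyl imidazole is C-acylated by the neutral magnesium enolate of the malonic half ester and decarboxylates on acidification, conditions that tolerate α-stereocentres (C7a), the lactone and the tert-butyl ester.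

Step 11
Reactants: 17 β-keto ester
Product: 18 hydroxy trione: 2-methoxycarbonyl-cyclopentane-1,3-dione (C1, C2, C3; enol form) cis-fused at C3a/C7a; C4–CH2OH free
Conditions: NaH (1.1 equiv), THF, 0 °C → rt; cold 0.5 M HCl; used crude
Reagents that add atoms: none
Why: Dieckmann-type (Lacey–Dieckmann) C-acylation: the β-keto ester enolate attacks the cis-disposed lactone carbonyl C3 in a 5-exo-trig closure, the ring alkoxide is expelled, and proton transfer to the highly stabilised 2-acyl-1,3-dione anion drives the reaction with one equivalent of base, the five-membered trione ring holding C3a/C7a cis.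

Step 12
Reactants: 18 hydroxy trione
Product: 20 C4 carboxylic acid of the trione, via C4 aldehyde 19 (not isolated)
Conditions: TPAP (10 mol %), NMO·H2O (10 equiv), MeCN, rt; aq. KHSO4
Reagents that add atoms: water, O
Why: Ley–Griffith oxidation in the presence of water takes the primary alcohol through the aldehyde hydrate to the acid, while the tricarbonyl unit is present as its ammonium enolate, which neither adds the alcohol nor is oxidised.

Step 13
Reactants: 20 trione acid
Product: 21 enol lactone C3–O–C(=O)–C4 (five-membered, cis-fused)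
Conditions: DCC, CH2Cl2, 0 °C → rt; filtration; used directly
Reagents that add atoms: none
Why: Carbodiimide dehydration gives the enol lactone by intramolecular O-acylation of the acidic enol, the five-membered ring to the cis-neighbouring C3 oxygen being favoured over a bridged six-membered ring at C1, which marks C3 with a carboxylate leaving group.

Step 14
Reactants: 21 enol lactone; 22 1-bromohexadecane
Product: 24 3-hexadecyl-2-methoxycarbonyl cyclopentenone with C4–CO2H, via hexadecylmagnesium bromide 23 (not isolated)
Conditions: 22, Mg, THF; CuBr·SMe2 (1 equiv), −40 °C; then 21, −78 → −40 °C; aq. NH4Cl then 1 M HCl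
Reagents that add atoms: none
Why: Organocopper addition–elimination at the β-carbon of a β-acyloxy alkylidene β-keto ester: the hexadecyl group adds to C3 and the enolate expels the C4 carboxylate irreversibly, which restores the C2=C3 enone and frees the C4 acid.

Step 15
Reactants: 24 enone acid
Product: 25 C4 methyl ester (C7 tert-butyl ester retained)
Conditions: TMSCHN2, MeOH/toluene (1:4), 0 °C
Reagents that add atoms: trimethylsilyldiazomethane, C[Si](C)(C)C=[N+]=[N-]
Why: Esterification with trimethylsilyldiazomethane in methanol methylates only the free carboxylic acid under neutral conditions.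

Step 16
Reactants: 25 tert-butyl ester
Product: 26 target acid CNP0252450.3
Conditions: 85% aq. H3PO4, toluene, rt
Reagents that add atoms: none
Why: Mild acidolysis of the tert-butyl ester (E1 loss of isobutene) should leave both methyl esters, the enone, the C5=C6 alkene and the stereocentres at C7 and C4 untouched.

Compound list
1 | isovanillic acid | COc1ccc(C(=O)O)cc1O | starting material
2 | tert-butyl 3-hydroxy-4-methoxybenzoate | COc1ccc(C(=O)OC(C)(C)C)cc1O | intermediate
3 | heptadecanal | CCCCCCCCCCCCCCCCC=O | starting material
4 | triethyl phosphonoacetate | CCOC(=O)CP(=O)(OCC)OCC | starting material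
5 | ethyl (E)-nonadec-2-enoate | CCCCCCCCCCCCCCCC/C=C/C(=O)OCC | intermediate
6 | (E)-nonadec-2-en-1-ol | CCCCCCCCCCCCCCCC/C=C/CO | intermediate
7 | mixed o-quinone monoketal: tert-butyl 4-methoxy-4-[(E)-nonadec-2-enyloxy]-3-oxocyclohexa-1,5-diene-1-carboxylate (racemic as formed) | CCCCCCCCCCCCCCCC/C=C/CO[C@@]1(OC)C=CC(C(=O)OC(C)(C)C)=CC1=O | intermediate (not isolated)
8 | cycloadduct: bicyclo[2.2.2]oct-5-en-2-one, C1 ketone between C6 and ketal C3 (OMe, O–CH2–C4 tetrahydrofuran), C7=C7a with CO2tBu on C7, C5 hexadecyl trans to the C4 arm (racemic as formed, resolved) | CCCCCCCCCCCCCCCC[C@@H]1[C@H]2C(=O)[C@@]3(OC)OC[C@@H]1[C@H]3C=C2C(=O)OC(C)(C)C | intermediate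
9 | cis-fused cyclobutanone (C1, C3, C3a, C7a) with C6=C7 enoate, ketal and tetrahydrofuran retained | CCCCCCCCCCCCCCCC[C@@H]1C=C(C(=O)OC(C)(C)C)[C@H]2C(=O)[C@@]3(OC)OC[C@@H]1[C@@H]23 | intermediate
10 | cyclobutanol of 9, C1–OH on the concave face (expected epimer) | CCCCCCCCCCCCCCCC[C@@H]1C=C(C(=O)OC(C)(C)C)[C@H]2[C@@H](O)[C@@]3(OC)OC[C@@H]1[C@@H]23 | intermediate
11 | deconjugated cyclobutanol: C5=C6, C7–H, CO2tBu cis to C1 | CCCCCCCCCCCCCCCCC1=C[C@@H](C(=O)OC(C)(C)C)[C@H]2[C@@H](O)[C@@]3(OC)OC[C@@H]1[C@@H]23 | intermediate
12 | deconjugated cyclobutanone | CCCCCCCCCCCCCCCCC1=C[C@@H](C(=O)OC(C)(C)C)[C@H]2C(=O)[C@@]3(OC)OC[C@@H]1[C@@H]23 | intermediate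
13 | acyloxy orthoester lactone C1(=O)–O–C3(OMe)(OCH2) | CCCCCCCCCCCCCCCCC1=C[C@@H](C(=O)OC(C)(C)C)[C@H]2C(=O)O[C@@]3(OC)OC[C@@H]1[C@@H]23 | intermediate (not isolated)
14 | lactone acid: C7a–CO2H (C1), cis-fused γ-lactone C3(=O)–O–CH2–C4, all four ring substituents cis | CCCCCCCCCCCCCCCCC1=C[C@@H](C(=O)OC(C)(C)C)[C@@H](C(=O)O)[C@H]2C(=O)OC[C@@H]12 | intermediate
15 | acyl imidazole of 14 | CCCCCCCCCCCCCCCCC1=C[C@@H](C(=O)OC(C)(C)C)[C@@H](C(=O)n3ccnc3)[C@H]2C(=O)OC[C@@H]12 | intermediate (not isolated)
16 | acylmalonic half ester (malonate CH configurationally labile, not specified) | CCCCCCCCCCCCCCCCC1=C[C@@H](C(=O)OC(C)(C)C)[C@@H](C(=O)C(C(=O)O)C(=O)OC)[C@H]2C(=O)OC[C@@H]12 | intermediate (not isolated)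
17 | β-keto ester C7a–C1(=O)–CH2–CO2Me with C3 γ-lactone | CCCCCCCCCCCCCCCCC1=C[C@@H](C(=O)OC(C)(C)C)[C@@H](C(=O)CC(=O)OC)[C@H]2C(=O)OC[C@@H]12 | intermediate
18 | hydroxy trione: cis-fused 2-methoxycarbonyl-cyclopentane-1,3-dione (enol form), C4–CH2OH | CCCCCCCCCCCCCCCCC1=C[C@@H](C(=O)OC(C)(C)C)[C@H]2C(=O)C(C(=O)OC)=C(O)[C@H]2[C@H]1CO | intermediate
19 | C4 aldehyde of the trione | CCCCCCCCCCCCCCCCC1=C[C@@H](C(=O)OC(C)(C)C)[C@H]2C(=O)C(C(=O)OC)=C(O)[C@H]2[C@H]1C=O | intermediate (not isolated)
20 | C4 carboxylic acid of the trione | CCCCCCCCCCCCCCCCC1=C[C@@H](C(=O)OC(C)(C)C)[C@H]2C(=O)C(C(=O)OC)=C(O)[C@H]2[C@H]1C(=O)O | intermediate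
21 | enol lactone C3–O–C(=O)–C4 | CCCCCCCCCCCCCCCCC1=C[C@@H](C(=O)OC(C)(C)C)[C@H]2C(=O)C(C(=O)OC)=C3OC(=O)[C@@H]1[C@@H]23 | intermediate
22 | 1-bromohexadecane | CCCCCCCCCCCCCCCCBr | starting material
23 | hexadecylmagnesium bromide | CCCCCCCCCCCCCCCC[Mg]Br | intermediate (not isolated)
24 | 3,5-dihexadecyl enone with C2 CO2Me, C4 CO2H, C7 CO2tBu | CCCCCCCCCCCCCCCCC1=C[C@@H](C(=O)OC(C)(C)C)[C@H]2C(=O)C(C(=O)OC)=C(CCCCCCCCCCCCCCCC)[C@H]2[C@H]1C(=O)O | intermediate
25 | C2, C4 dimethyl ester, C7 tert-butyl ester | CCCCCCCCCCCCCCCCC1=C[C@@H](C(=O)OC(C)(C)C)[C@H]2C(=O)C(C(=O)OC)=C(CCCCCCCCCCCCCCCC)[C@H]2[C@H]1C(=O)OC | intermediate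
26 | CNP0252450.3 | CCCCCCCCCCCCCCCCC1=C[C@@H](C(=O)O)[C@H]2C(=O)C(C(=O)OC)=C(CCCCCCCCCCCCCCCC)[C@H]2[C@H]1C(=O)OC | target

Total step count: 16. Longest linear sequence: 15 steps (3 → 26 through steps 2–16).

Steps most likely to fail

Step 14. The organocopper reagent may attack the acyl carbon of the enol lactone (acyl transfer to give a C4 ketone) or add a second time to the product enone, instead of clean addition–elimination at C3. The fallback sets out from 21 and removes the acylating group before the chain is introduced. Hydrogen chloride (4 M in dioxane, CH2Cl2, 0 °C) opens the enol lactone, chloride adding to C3 and expelling the C4 carboxylate, to give the 3-chloro enone acid F1. Trimethylsilyldiazomethane converts it into the 3-chloro enone methyl ester F2, an ordinary β-chloro enone. The organocopper reagent made from 23 then replaces chloride by addition–elimination, and the route is rejoined at 25.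

Step 11. The stabilised β-keto ester enolate may fail to C-acylate on the lactone, through O-acylation or through retro-Claisen cleavage by the liberated alkoxide. The fallback sets out from 17 and reverses the order of bond formation. After the β-keto ester is masked as its sodium enolate, 23 (with anhydrous CeCl3, THF, −78 °C) adds once to the lactone carbonyl to give the hydroxy diketo ester F3 (C3 hexadecyl ketone, C4–CH2OH, in equilibrium with its lactol). TPAP/NMO·H2O oxidises the open form to the keto acid F4. Intramolecular Knoevenagel condensation of the β-keto ester methylene with the C3 ketone (piperidinium acetate, benzene, 50 °C) then closes the cyclopentenone, and the route is rejoined at 24.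

Step 9. Peracetic acid formed in the medium may epoxidise the nucleophilic C5=C6 alkene of 12 in competition with oxidation of the ketone. The fallback sets out from 9, whose only alkene is the electron-poor enoate, and moves the oxygen insertion ahead of the alkene shift. mCPBA/NaHCO3 (CH2Cl2, 0 °C) gives the conjugated acyloxy orthoester lactone F5, which aqueous acetic acid in THF hydrolyses to the conjugated lactone acid F6. Deconjugative protonation is then run on the polyanion (LDA, 3.5 equiv, HMPA, THF, −78 °C; inverse quench into AcOH), which rejoins the route at 14 and makes steps 6–8 unnecessary.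

Further compounds
F1 | step 14 | 3-chloro enone acid (C3–Cl, C4–CO2H) | CCCCCCCCCCCCCCCCC1=C[C@@H](C(=O)OC(C)(C)C)[C@H]2C(=O)C(C(=O)OC)=C(Cl)[C@H]2[C@H]1C(=O)O
F2 | step 14 | 3-chloro enone methyl ester | CCCCCCCCCCCCCCCCC1=C[C@@H](C(=O)OC(C)(C)C)[C@H]2C(=O)C(C(=O)OC)=C(Cl)[C@H]2[C@H]1C(=O)OC
F3 | step 11 | hydroxy diketo ester (C3 hexadecyl ketone, C4–CH2OH, C1 β-keto ester) | CCCCCCCCCCCCCCCCC1=C[C@@H](C(=O)OC(C)(C)C)[C@@H](C(=O)CC(=O)OC)[C@@H](C(=O)CCCCCCCCCCCCCCCC)[C@H]1CO
F4 | step 11 | keto acid (C3 hexadecyl ketone, C4–CO2H, C1 β-keto ester) | CCCCCCCCCCCCCCCCC1=C[C@@H](C(=O)OC(C)(C)C)[C@@H](C(=O)CC(=O)OC)[C@@H](C(=O)CCCCCCCCCCCCCCCC)[C@H]1C(=O)O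
F5 | step 9 | conjugated acyloxy orthoester lactone | CCCCCCCCCCCCCCCC[C@@H]1C=C(C(=O)OC(C)(C)C)[C@H]2C(=O)O[C@@]3(OC)OC[C@@H]1[C@@H]23
F6 | step 9 | conjugated lactone acid | CCCCCCCCCCCCCCCC[C@@H]1C=C(C(=O)OC(C)(C)C)[C@@H](C(=O)O)[C@H]2C(=O)OC[C@@H]12
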